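Two questions stand on this flask, and the two earlier runs can answer them once I find what stays constant between them.

| flask | Q | J | E | remark | time |
|---|---|---|---|---|---|
| north-west | 28 mM | 3 equiv | 2 mM | run made earlier |  |
| south-west | 44 mM | 3 equiv | 2 mM | run made earlier |  |
| flask | 20 mM | 3.00 equiv | 2.00 mM |  | 30 min |

* the species in which most of what was charged as Q, at 30 min sits (G / X / Q)
* the largest share itself, whichever of these holds it, in percent of the Q charged

- Q is a solid; its amount is given per volume of the solution
- candidate steps: X <-> G; D + J -> X; Q <-> D; Q + E -> L; J -> Z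
- at the start none of Q is in solution
- as a choice and as an amount asked, Q means what is still solid

- north-west (time / min: G / %, Q / %, X / %): 2.50: 0, 86.1, 1.0; 4.00: 0, 81.6, 2.1; 6.00: 0.4, 76.9, 4.5; 10.0: 0, 74.0, 8.2; 20.0: 1.0, 65.8, 9.9; 30.0: 2.3, 61.2, 13.4
- south-west (time / min: G / %, Q / %, X / %): 2.50: 0.2, 90.2, 0.2; 4.00: 0.9, 87.1, 0; 6.00: 0.7, 88.2, 5.6; 10.0: 0, 80.6, 5.2; 20.0: 2.3, 73.5, 11.3; 30.0: 1.5, 71.2, 12.8

(standard deviation of a reading: 1 percentage point)

The last rows of the two tables, at 30.0 min, carry the argument. The solid Q lost 10.9 mM in the north-west run and 12.7 mM in the south-west run, although the charge rose from 28 mM to 44 mM. I subtract the columns X and G from those losses, which leaves 6.47 mM and 6.38 mM. These two readings agree within the scatter. Their mean, 6.42 mM, I freeze as the hold-up H, the Q in mM that has left the solid and is neither X nor G. It can sit in D and L, which no column shows.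

X plus G reads 15.7% and 14.3% of the charge at the same 3 equiv of J, so I take the mean, 15.0%, for this flask. By this reckoning the flask keeps 52.9% of its 20 mM as solid, more than X and G together, so my answer is Q.

The forecast, calling the plateau “reached quickly and independent of the charge”, gives Q at 53%.

The flask gives Q at 50.4%, with 14.4% in X and 2.45% in G.

    X ⇌ G (K = 0.320, k = 0.0140 min⁻¹)
    D + J → X (k = 1.40 L mol⁻¹ min⁻¹)
    Q ⇌ D, rate k3*(cs3 - [D]) while solid is left; crystals form when [D] > cs3 (solubility = 4.80 mM, k = 0.250 min⁻¹)
    Q + E → L (k = 16.0 L mol⁻¹ min⁻¹)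
    J → Z (k = 0.0660 min⁻¹)

In this flask H comes to 6.55 mM, made up of D at 4.55 mM and L at 2.00 mM. H stays this small because of the low solubility of D: with that taken away, this flask ends with 0% solid instead of 50.4%. A neighbouring flask, the same but with 0.750 equiv of J, holds 4.56% as X and G, so the frozen H leaves 63.3% solid, and that neighbour stands at 61.8%.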